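## Retrosynthetic overview
1. The 3(2H)-furanone is the last ring. It opens to a ten-membered α′-hydroxy enynone, and it is closed by transannular 5-endo-dig attack of O10 on C3 under gold catalysis.
2. The C8 ester is installed by Mitsunobu inversion of an 8S carbinol with (R)-2-methylbutanoic acid.
3. The ten-membered carbocycle (second ring) and the α-methylene-γ-lactone both arise from one intramolecular Barbier allylation. It forms C7–C8 from a 3-(bromomethyl)butenolide and the C8 aldehyde.
4. C3–C4 is a Sonogashira bond between a (Z)-iodoalkenyl butenolide and a terminal ynone aldehyde. The butenolide is the first ring (RCM), C6 comes from a lipase resolution, and the Z-iodide comes from trans-hydroalumination.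
5. The ynone aldehyde (C8–C10, C14, C1–C3) comes from (S)-citramalic acid, which supplies C10.

Assumption 1: C1–C15 are germacrane numbers (C1 ketone, C3 and C10 the furanone ether carbons, C6 the lactone carbinol, C8 the ester carbinol, C13 the exocyclic methylene, C15 the CH2OH).
Assumption 2: All purchased building blocks, including (S)-citramalic acid and (R)-2-methylbutanoic acid, are taken as commercially available.

## Route

Step 1
Reactants: 1 (S)-citramalic acid [(2S)-2-hydroxy-2-methylbutanedioic acid]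
Product: 2 2-[(4S)-2,2,4-trimethyl-5-oxo-1,3-dioxolan-4-yl]acetic acid
Conditions: Me2C(OMe)2, TsOH·H2O (cat.), acetone, rt
Reagents that add atoms: 2,2-dimethoxypropane, COC(C)(C)OC
Why: Acid-catalysed transacetalisation closes the five-membered dioxolanone on the α-hydroxy acid only, which differentiates the two carboxyls, while C10 (S) comes from the chiral pool and is not touched.

Step 2
Reactants: 2 2-[(4S)-2,2,4-trimethyl-5-oxo-1,3-dioxolan-4-yl]acetic acid
Product: 4 (3S)-3-hydroxy-3-methyloxolan-2-one, via (5S)-5-(2-hydroxyethyl)-2,2,5-trimethyl-1,3-dioxolan-4-one 3 (not isolated)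
Conditions: BH3·THF, THF, 0 °C to rt; MeOH quench, evaporate; TsOH·H2O (cat.), CH2Cl2, rt
Reagents that add atoms: none
Why: Chemoselective borane reduction of the free acid (the dioxolanone is inert) is followed by acid-catalysed translactonisation with loss of acetone, and the quaternary C10 centre cannot epimerise.

Step 3
Reactants: 4 (3S)-3-hydroxy-3-methyloxolan-2-one
Product: 5 (3S)-3-methyl-3-[(triethylsilyl)oxy]oxolan-2-one
Conditions: TESOTf, 2,6-lutidine, CH2Cl2, 0 °C to rt
Reagents that add atoms: triethylsilyl triflate, CC[Si](CC)(CC)OS(=O)(=O)C(F)(F)F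
Why: Silyl triflate silylation of the hindered tertiary alcohol masks O10 so that it cannot add to the ynone before the macrocycle exists.

Step 4
Reactants: 5 (3S)-3-methyl-3-[(triethylsilyl)oxy]oxolan-2-one; 6 ethynylmagnesium bromide
Product: 8 (4S)-6-hydroxy-4-methyl-4-[(triethylsilyl)oxy]hex-1-yn-3-one, via bromomagnesium (3S)-2-ethynyl-3-methyl-3-[(triethylsilyl)oxy]oxolan-2-olate (C2 epimers) 7 (not isolated)
Conditions: HC≡CMgBr (1.3 equiv), THF, −78 to −10 °C; sat. aq. NH4Cl
Reagents that add atoms: none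
Why: Acetylide addition to a lactone (nucleophilic acyl substitution) stops after one addition, because the lactolate persists until the quench and the carbonyl is flanked by a quaternary carbon.

Step 5
Reactants: 8 (4S)-6-hydroxy-4-methyl-4-[(triethylsilyl)oxy]hex-1-yn-3-one
Product: 9 (3S)-3-methyl-4-oxo-3-[(triethylsilyl)oxy]hex-5-ynal
Conditions: Dess–Martin periodinane, CH2Cl2, 0 °C to rt
Reagents that add atoms: none
Why: Dess–Martin oxidation of the primary alcohol runs without base, so the terminal ynone and the β-silyloxy aldehyde survive.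

Step 6
Reactants: 10 tert-butyldimethyl(prop-2-yn-1-yloxy)silane; 11 acrolein
Product: 13 (±)-6-[(tert-butyldimethylsilyl)oxy]hex-1-en-4-yn-3-ol, via lithium 3-[(tert-butyldimethylsilyl)oxy]prop-1-yn-1-ide 12 (not isolated)
Conditions: n-BuLi, THF, −78 °C; acrolein, −78 °C; sat. aq. NH4Cl
Reagents that add atoms: none
Why: 1,2-Addition of a lithium acetylide to the enal assembles C15–C4–C5–C6–C7, with C6 formed racemic at this stage.

Step 7
Reactants: 13 (±)-6-[(tert-butyldimethylsilyl)oxy]hex-1-en-4-yn-3-ol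
Product: 14 (3S)-6-[(tert-butyldimethylsilyl)oxy]hex-1-en-4-yn-3-ol
Conditions: Novozym 435 (CAL-B), vinyl acetate, hexane/MTBE, 30 °C, run to about 55 % conversion, chromatography
Reagents that add atoms: none
Why: In this lipase kinetic resolution the Kazlauskas rule (large alkynyl arm, medium vinyl) predicts acetylation of the (R)-alcohol, so the (S)-alcohol that carries the C6 configuration of the target is left behind in high ee.

Step 8
Reactants: 14 (3S)-6-[(tert-butyldimethylsilyl)oxy]hex-1-en-4-yn-3-ol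
Product: 16 (3S,4Z)-6-[(tert-butyldimethylsilyl)oxy]-5-iodohexa-1,4-dien-3-ol, via sodium (5S)-5-ethenyl-3-{[(tert-butyldimethylsilyl)oxy]methyl}-2,2-bis(2-methoxyethoxy)-2,5-dihydro-1,2-oxaaluminol-2-uide 15 (not isolated)
Conditions: Red-Al, THF, 0 °C to rt; I2, THF, −78 °C; aq. Rochelle salt
Reagents that add atoms: iodine, II
Why: Hydroxyl-directed trans-hydroalumination puts Al on C4 cis to C6 inside the cyclic alanate, and iodinolysis with retention gives only the Z-iodide, which is the C3/C6-cis geometry of C4=C5.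

Step 9
Reactants: 16 (3S,4Z)-6-[(tert-butyldimethylsilyl)oxy]-5-iodohexa-1,4-dien-3-ol; 17 acryloyl chloride
Product: 18 (3S,4Z)-6-[(tert-butyldimethylsilyl)oxy]-5-iodohexa-1,4-dien-3-yl prop-2-enoate
Conditions: acryloyl chloride, i-Pr2NEt, CH2Cl2, −20 to 0 °C
Reagents that add atoms: none
Why: O-Acylation with an acid chloride leaves the C6–O bond intact, so C6 is retained.

Step 10
Reactants: 18 (3S,4Z)-6-[(tert-butyldimethylsilyl)oxy]-5-iodohexa-1,4-dien-3-yl prop-2-enoate; 19 formaldehyde
Product: 20 (3S,4Z)-6-[(tert-butyldimethylsilyl)oxy]-5-iodohexa-1,4-dien-3-yl 2-(hydroxymethyl)prop-2-enoate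
Conditions: 37 % aq. HCHO, DABCO, 1,4-dioxane/H2O, rt
Reagents that add atoms: none
Why: Morita–Baylis–Hillman hydroxymethylation of the acrylate installs C13 as a free allylic alcohol, a group that tolerates the later palladium step where an allylic bromide would not.

Step 11
Reactants: 20 (3S,4Z)-6-[(tert-butyldimethylsilyl)oxy]-5-iodohexa-1,4-dien-3-yl 2-(hydroxymethyl)prop-2-enoate
Product: 21 (5S)-5-[(1Z)-3-[(tert-butyldimethylsilyl)oxy]-2-iodoprop-1-en-1-yl]-3-(hydroxymethyl)furan-2(5H)-one
Conditions: Grubbs II (5 mol %), 1,4-benzoquinone (10 mol %), CH2Cl2 (5 mM), reflux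
Reagents that add atoms: none
Why: Ring-closing metathesis between the terminal vinyl group and the 1,1-disubstituted acrylate closes the butenolide (C7=C11), while the trisubstituted iodoalkene is inert and C6 is untouched.

Step 12
Reactants: 21 (5S)-5-[(1Z)-3-[(tert-butyldimethylsilyl)oxy]-2-iodoprop-1-en-1-yl]-3-(hydroxymethyl)furan-2(5H)-one; 9 (3S)-3-methyl-4-oxo-3-[(triethylsilyl)oxy]hex-5-ynal
Product: 22 (3S,7E)-7-{[(tert-butyldimethylsilyl)oxy]methyl}-8-[(2R)-4-(hydroxymethyl)-5-oxo-2,5-dihydrofuran-2-yl]-3-methyl-4-oxo-3-[(triethylsilyl)oxy]oct-7-en-5-ynal (C3 and C6 cis on C4=C5)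
Conditions: PdCl2(PPh3)2 (5 mol %), CuI (10 mol %), i-Pr2NEt (1.5 equiv), THF, 0 °C, slow addition of 9
Reagents that add atoms: none
Why: Sonogashira coupling forms C3–C4 with retention of the alkene geometry, and the acidic ynone C–H allows a hindered tertiary amine at 0 °C, which spares the base-sensitive C6–H and the aldehyde.

Step 13
Reactants: 22 (the C13 allylic alcohol from step 12)
Product: 23 (3S,7E)-8-[(2R)-4-(bromomethyl)-5-oxo-2,5-dihydrofuran-2-yl]-7-{[(tert-butyldimethylsilyl)oxy]methyl}-3-methyl-4-oxo-3-[(triethylsilyl)oxy]oct-7-en-5-ynal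
Conditions: NBS, Me2S, CH2Cl2, −30 °C; add 22; warm to 0 °C
Reagents that add atoms: N-bromosuccinimide, O=C1CCC(=O)N1Br
Why: Corey–Kim bromination activates the only free (primary allylic) hydroxyl and bromide displaces it by SN2 under neutral, phosphine-free conditions that spare the aldehyde, the ynone and both silyl ethers.

Step 14
Reactants: 23 (the C13 allylic bromide from step 13)
Product: 25 (6R,7R,8S,10S)-15-[(tert-butyldimethylsilyl)oxy]-8-hydroxy-1-oxo-10-[(triethylsilyl)oxy]germacra-4,11(13)-dien-2-yn-12,6-olide (ten-membered ring, C3/C6 cis on C4=C5, 6,7-trans lactone), via the C13 allylindium species (drawn as R–InBr2) 24 (not isolated)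
Conditions: In powder (5 equiv), THF/H2O 4:1, syringe-pump addition of 23, final 1 mM, rt
Reagents that add atoms: none
Why: In this intramolecular Barbier (SE2′) allylation the rigid enyne tether lets the aldehyde reach C7 only on the butenolide face opposite C5 (6,7-trans, 7R), and the ring-locked E-type allylmetal reacts through a Zimmerman–Traxler chair with C9 equatorial to give the 7,8-anti carbinol (8S).

Step 15
Reactants: 25 (the 8S carbinol from step 14); 26 (R)-2-methylbutanoic acid
Product: 27 (6R,7R,8R,10S)-15-[(tert-butyldimethylsilyl)oxy]-8-{[(2R)-2-methylbutanoyl]oxy}-1-oxo-10-[(triethylsilyl)oxy]germacra-4,11(13)-dien-2-yn-12,6-olide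
Conditions: PPh3 and DIAD premixed, toluene, 0 °C; then 26 and 25; 0 °C to rt
Reagents that add atoms: none
Why: Mitsunobu esterification displaces the activated C8–O bond by SN2 with the carboxylate and inverts C8 from S to R, and the acid's α-centre is safe because its acyl carbon is never activated.

Step 16
Reactants: 27 (the bis-silyl ester from step 15)
Product: 28 (6R,7R,8R,10S)-10,15-dihydroxy-8-{[(2R)-2-methylbutanoyl]oxy}-1-oxogermacra-4,11(13)-dien-2-yn-12,6-olide
Conditions: HF·pyridine, pyridine, THF, 0 °C to rt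
Reagents that add atoms: none
Why: Buffered fluoride desilylation removes the tertiary TES and the primary TBS ether in one operation without touching the ester, the α-methylene lactone or any stereocentre.

Step 17
Reactants: 28 (the diol ynone from step 16)
Product: 29 target, (6R,7R,8R,10S)-3,10-epoxy-15-hydroxy-8-{[(2R)-2-methylbutanoyl]oxy}-1-oxogermacra-2,4Z,11(13)-trien-12,6-olide
Conditions: (4-CF3C6H4)3PAuCl (5 mol %), AgOTf (5 mol %), toluene, rt
Reagents that add atoms: none
Why: Gold(I)-catalysed 5-endo-dig cycloisomerisation of the α′-hydroxy ynone sends O10 to the β-carbon C3 (C15–OH could only attack the electronically mismatched C2) and closes the 3(2H)-furanone with no change at C10.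

## Compound list
1 | (S)-citramalic acid | OC(=O)[C@](C)(CC(=O)O)O | starting material
2 | 2-[(4S)-2,2,4-trimethyl-5-oxo-1,3-dioxolan-4-yl]acetic acid | O=C1[C@](C)(CC(=O)O)OC(C)(C)O1 | intermediate
3 | (5S)-5-(2-hydroxyethyl)-2,2,5-trimethyl-1,3-dioxolan-4-one (not isolated) | O=C1[C@](C)(CCO)OC(C)(C)O1 | intermediate
4 | (3S)-3-hydroxy-3-methyloxolan-2-one | O=C1[C@](C)(CCO1)O | intermediate
5 | (3S)-3-methyl-3-[(triethylsilyl)oxy]oxolan-2-one | O=C1[C@](C)(CCO1)O[Si](CC)(CC)CC | intermediate
6 | ethynylmagnesium bromide | C#C[Mg]Br | starting material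
7 | bromomagnesium (3S)-2-ethynyl-3-methyl-3-[(triethylsilyl)oxy]oxolan-2-olate, C2 epimers (not isolated) | C#CC1(O[Mg]Br)OCC[C@]1(C)O[Si](CC)(CC)CC | intermediate
8 | (4S)-6-hydroxy-4-methyl-4-[(triethylsilyl)oxy]hex-1-yn-3-one | C#CC(=O)[C@](C)(CCO)O[Si](CC)(CC)CC | intermediate
9 | (3S)-3-methyl-4-oxo-3-[(triethylsilyl)oxy]hex-5-ynal | C#CC(=O)[C@](C)(CC=O)O[Si](CC)(CC)CC | intermediate
10 | tert-butyldimethyl(prop-2-yn-1-yloxy)silane | C#CCO[Si](C)(C)C(C)(C)C | starting material
11 | acrolein | C=CC=O | starting material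
12 | lithium 3-[(tert-butyldimethylsilyl)oxy]prop-1-yn-1-ide (not isolated) | [Li]C#CCO[Si](C)(C)C(C)(C)C | intermediate
13 | (±)-6-[(tert-butyldimethylsilyl)oxy]hex-1-en-4-yn-3-ol | C=CC(O)C#CCO[Si](C)(C)C(C)(C)C | intermediate
14 | (3S)-6-[(tert-butyldimethylsilyl)oxy]hex-1-en-4-yn-3-ol | O[C@@H](C=C)C#CCO[Si](C)(C)C(C)(C)C | intermediate
15 | sodium cyclic alkenylalanate, (5S) (not isolated) | [Na+].C=C[C@H]1C=C(CO[Si](C)(C)C(C)(C)C)[Al-](OCCOC)(OCCOC)O1 | intermediate
16 | (3S,4Z)-6-[(tert-butyldimethylsilyl)oxy]-5-iodohexa-1,4-dien-3-ol | O[C@@H](C=C)/C=C(/CO[Si](C)(C)C(C)(C)C)I | intermediate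
17 | acryloyl chloride | C=CC(=O)Cl | starting material
18 | (3S,4Z)-6-[(tert-butyldimethylsilyl)oxy]-5-iodohexa-1,4-dien-3-yl prop-2-enoate | C=CC(=O)O[C@@H](C=C)/C=C(/CO[Si](C)(C)C(C)(C)C)I | intermediate
19 | formaldehyde | C=O | starting material
20 | (3S,4Z)-6-[(tert-butyldimethylsilyl)oxy]-5-iodohexa-1,4-dien-3-yl 2-(hydroxymethyl)prop-2-enoate | C=C(CO)C(=O)O[C@@H](C=C)/C=C(/CO[Si](C)(C)C(C)(C)C)I | intermediate
21 | (5S)-5-[(1Z)-3-[(tert-butyldimethylsilyl)oxy]-2-iodoprop-1-en-1-yl]-3-(hydroxymethyl)furan-2(5H)-one | O=C1O[C@@H](C=C1CO)/C=C(/CO[Si](C)(C)C(C)(C)C)I | intermediate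
22 | coupled enynone aldehyde with C13–OH, (6R,10S) | O=C1O[C@@H](C=C1CO)/C=C(/CO[Si](C)(C)C(C)(C)C)C#CC(=O)[C@](C)(CC=O)O[Si](CC)(CC)CC | intermediate
23 | coupled enynone aldehyde with C13–Br, (6R,10S) | O=C1O[C@@H](C=C1CBr)/C=C(/CO[Si](C)(C)C(C)(C)C)C#CC(=O)[C@](C)(CC=O)O[Si](CC)(CC)CC | intermediate
24 | C13 allylindium species drawn as R–InBr2 (not isolated) | O=C1O[C@@H](C=C1C[In](Br)Br)/C=C(/CO[Si](C)(C)C(C)(C)C)C#CC(=O)[C@](C)(CC=O)O[Si](CC)(CC)CC | intermediate
25 | (6R,7R,8S,10S) macrocyclic carbinol | C=C1C(=O)O[C@@H]2/C=C(/CO[Si](C)(C)C(C)(C)C)C#CC(=O)[C@](C)(C[C@H](O)[C@@H]12)O[Si](CC)(CC)CC | intermediate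
26 | (R)-2-methylbutanoic acid | CC[C@@H](C)C(=O)O | starting material
27 | (6R,7R,8R,10S) macrocyclic (2R)-2-methylbutanoate, bis-silyl ether | C=C1C(=O)O[C@@H]2/C=C(/CO[Si](C)(C)C(C)(C)C)C#CC(=O)[C@](C)(C[C@@H](OC(=O)[C@H](C)CC)[C@@H]12)O[Si](CC)(CC)CC | intermediate
28 | (6R,7R,8R,10S) 10,15-dihydroxy enynone | C=C1C(=O)O[C@@H]2/C=C(/CO)C#CC(=O)[C@](C)(C[C@@H](OC(=O)[C@H](C)CC)[C@@H]12)O | intermediate
29 | CNP0307052.2 | C=C1C(=O)O[C@@H]2/C=C(/CO)C3=CC(=O)[C@](C)(C[C@@H](OC(=O)[C@H](C)CC)[C@@H]12)O3 | target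

## Totals and risks
Total step count: 17.
Longest linear sequence: 12 steps (steps 6–17, from 10 and 11). The citramalate branch is 11 steps (steps 1–5 and 12–17).

**Step 14, macrocyclic Barbier allylation.** The risks are ring closure against oligomerisation or protonolysis, and facial control at C7. The fallback sets out from 21 (with 9) and comes back at 25, and it reverses the order of the two C–C bond formations.
- Compound 21 is brominated with NBS/Me2S to (5S)-3-(bromomethyl)-5-[(1Z)-3-[(tert-butyldimethylsilyl)oxy]-2-iodoprop-1-en-1-yl]furan-2(5H)-one F3.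
- An intermolecular indium Barbier reaction of this bromolactone with 9 sets C7 and C8 under purely reagent-controlled conditions: attack anti to the C5 arm and a chair transition state.
- It gives the open-chain (4S,6S)-6-{(2S,3R)-2-[(1Z)-3-[(tert-butyldimethylsilyl)oxy]-2-iodoprop-1-en-1-yl]-4-methylidene-5-oxooxolan-3-yl}-6-hydroxy-4-methyl-4-[(triethylsilyl)oxy]hex-1-yn-3-one F4.
- The ten-membered ring is then closed at C3–C4 by intramolecular Sonogashira coupling (Pd(PPh3)4, CuI, i-Pr2NEt, THF, 1 mM, syringe pump) to give 25.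

**Step 15, Mitsunobu inversion.** C8 is a hindered, β-branched carbinol, elimination towards C7 can compete, and PPh3 is used in the presence of an ynone. The fallback sets out from 25 and comes back at 27, and it separates activation from displacement.
- Compound 25 is converted with ClCH2SO2Cl and pyridine into the isolable (6R,7S,8S,10S)-8-chloromethanesulfonate F5.
- This is displaced with caesium (R)-2-methylbutanoate (from 26 and Cs2CO3) and 18-crown-6 in toluene, a phosphine-free SN2 inversion that gives 27.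

**Step 12, Sonogashira coupling.** The terminal ynone is amine-sensitive, and C6–H is acidic in 21 and 22. The fallback sets out from 5 and comes back at 22, and it replaces the copper acetylide and amine by a preformed alkynylstannane.
- Lithium (tributylstannyl)acetylide is added to 5 to give (4S)-6-hydroxy-4-methyl-4-[(triethylsilyl)oxy]-1-(tributylstannyl)hex-1-yn-3-one F1.
- Dess–Martin oxidation gives (3S)-3-methyl-4-oxo-3-[(triethylsilyl)oxy]-6-(tributylstannyl)hex-5-ynal F2.
- A base-free Stille coupling of this stannane with 21 (Pd2(dba)3, AsPh3, DMF, rt) gives 22.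

## Further compounds
F1 | step 12 | (4S)-6-hydroxy-4-methyl-4-[(triethylsilyl)oxy]-1-(tributylstannyl)hex-1-yn-3-one | CCCC[Sn](CCCC)(CCCC)C#CC(=O)[C@](C)(CCO)O[Si](CC)(CC)CC
F2 | step 12 | (3S)-3-methyl-4-oxo-3-[(triethylsilyl)oxy]-6-(tributylstannyl)hex-5-ynal | CCCC[Sn](CCCC)(CCCC)C#CC(=O)[C@](C)(CC=O)O[Si](CC)(CC)CC
F3 | step 14 | (5S)-3-(bromomethyl)-5-[(1Z)-3-[(tert-butyldimethylsilyl)oxy]-2-iodoprop-1-en-1-yl]furan-2(5H)-one | O=C1O[C@@H](C=C1CBr)/C=C(/CO[Si](C)(C)C(C)(C)C)I
F4 | step 14 | (4S,6S)-6-{(2S,3R)-2-[(1Z)-3-[(tert-butyldimethylsilyl)oxy]-2-iodoprop-1-en-1-yl]-4-methylidene-5-oxooxolan-3-yl}-6-hydroxy-4-methyl-4-[(triethylsilyl)oxy]hex-1-yn-3-one | C=C1C(=O)O[C@H](/C=C(/CO[Si](C)(C)C(C)(C)C)I)[C@H]1[C@@H](O)C[C@](C)(O[Si](CC)(CC)CC)C(=O)C#C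
F5 | step 15 | (6R,7S,8S,10S)-8-chloromethanesulfonate of 25 | C=C1C(=O)O[C@@H]2/C=C(/CO[Si](C)(C)C(C)(C)C)C#CC(=O)[C@](C)(C[C@H](OS(=O)(=O)CCl)[C@@H]12)O[Si](CC)(CC)CC
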